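**Assumptions (one line each)**
- The following are treated as commercially available: (E)-pent-3-en-2-one, 2-methylprop-1-enylboronic acid, Ph3P=C(Me)CHO, 5-(benzylsulfonyl)-1-phenyltetrazole, PhNTf2, Et2Zn, pyruvic acid and 2-(trimethylsilyl)ethanol.
- The (S)-BINOL catalyst is assumed to give the (R)-adduct. If it gives the opposite sense, the (R)-BINOL enantiomer is used.
- Atom labels A1–A9 in the "Why" lines refer to the target SMILES, A1 being the Et-bearing ring carbon and A9 the last ring-fusion CH.

**Retrosynthetic overview**
1. The target acid comes from the TMSE ester of the Et-cyclopentene, made by Negishi ethylation of an enol triflate. The cyclopentene C=C is therefore installed last, from a cyclopentanone.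
2. That trans-fused hydrindanone (17) comes from one intramolecular Diels–Alder (IMDA) of a pentaene enedione ester (16). This closes the cyclohexene and the cyclopentanone together and sets A4, A9, A8 and A7, including the vicinal quaternary pair.
3. Compound 16 comes from aldol/dehydration of methyl ketone 11 with TMSE pyruvate. Ketone 11 comes from enal 6 by two E-selective Wittig reactions and one Julia–Kocienski olefination. Enal 6 comes from SeO2 oxidation of the isobutenyl group of 3.
4. Ketone 3 carries the only tertiary stereocentre that is built first (A3). It comes from BINOL-catalysed asymmetric conjugate alkenylation of pentenone 1 with boronic acid 2.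

**Route**

**Step 1**
Reactants: 1 (E)-pent-3-en-2-one; 2 2-methylprop-1-en-1-ylboronic acid
Product: 3 (R)-4,6-dimethylhept-5-en-2-one
Conditions: 2 (1.5 equiv), i-PrOH (3 equiv), (S)-3,3′-Br2-BINOL (15 mol%), PhMe, 4 Å MS, 40 °C, 72 h
Reagents that add atoms: none beyond the isobutenyl group of 2
Why: The BINOL-boronate exchange gives a chiral alkenyl borate that delivers the alkenyl group 1,4 through a cyclic boron-bound transition state (metal-free asymmetric conjugate alkenylation), setting A3 (R).

**Step 2**
Reactants: 3; 4 tert-butyl hydroperoxide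
Product: 5 (R,E)-7-hydroxy-4,6-dimethylhept-5-en-2-one
Conditions: SeO2 (10 mol%), 4 (2 equiv), CH2Cl2, 0 °C → rt
Reagents that add atoms: TBHP, CC(C)(C)OO (source of the OH oxygen)
Why: Riley allylic oxidation of the trisubstituted alkene occurs at the methyl trans to the chain, giving the E-allylic alcohol. That geometry later puts A3 trans to A6 in the diene. The methyl ketone and A3 are untouched.

**Step 3**
Reactants: 5
Product: 6 (R,E)-2,4,6-… i.e. (R,E)-2,4-dimethyl-6-oxohept-2-enal
Conditions: MnO2 (15 equiv), CH2Cl2, rt
Reagents that add atoms: none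
Why: MnO2 oxidation of an allylic alcohol is chemoselective, so the ketone is not touched. The neutral conditions avoid γ-epimerisation at A3.

**Step 4**
Reactants: 6; 7 2-(triphenylphosphoranylidene)propanal
Product: 8 (2E,4E,6R)-2,4,6-trimethyl-8-oxonona-2,4-dienal
Conditions: 7 (1.5 equiv), PhMe, 80 °C, 12 h, dark
Reagents that add atoms: 7, CC(C=O)=P(c1ccccc1)(c1ccccc1)c1ccccc1 (supplies the C(Me)CHO unit)
Why: Stabilised-ylide Wittig olefination (Wittig reaction) is E-selective and reacts with the enal but not the ketone. It places the aldehyde trans to A5, which is the required diene geometry.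

**Step 5**
Reactants: 8; 7
Product: 9 (2E,4E,6E,8R)-2,4,6,8-tetramethyl-10-oxoundeca-2,4,6-trienal
Conditions: 7 (1.5 equiv), PhMe, 80 °C, 12 h, dark
Reagents that add atoms: 7, CC(C=O)=P(c1ccccc1)(c1ccccc1)c1ccccc1
Why: A second E-selective stabilised Wittig reaction extends the chain with the C(Me)CHO unit. This gives the Ca=Cb(Me) alkene with the E geometry the target needs.

**Step 6**
Reactants: 9; 10 5-(benzylsulfonyl)-1-phenyl-1H-tetrazole
Product: 11 (4R,5E,7E,9E,11E)-4,6,8,10-tetramethyl-12-phenyldodeca-5,7,9,11-tetraen-2-one
Conditions: 10 (1.3 equiv), KHMDS (1.25 equiv), DME, –60 °C; add 9; –60 °C → rt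
Reagents that add atoms: 10, O=S(=O)(Cc1ccccc1)c1nnnn1-c1ccccc1 (supplies the =CHPh group)
Why: Julia–Kocienski olefination gives the E-styryl unit. The benzylic tetrazolyl sulfone anion is less basic than the ketone enolate, so the methyl ketone survives.

**Step 7 (parallel branch, independent of Steps 1–6)**
Reactants: 12 pyruvic acid; 13 2-(trimethylsilyl)ethanol
Product: 14 2-(trimethylsilyl)ethyl pyruvate
Conditions: DCC, DMAP (cat.), CH2Cl2, 0 °C → rt
Reagents that add atoms: none beyond the two reactants
Why: Steglich esterification. The TMSE ester is stable to the later base, Lewis acid and Pd conditions. It is removed by fluoride even though the carboxyl is hindered.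

**Step 8**
Reactants: 11; 14
Product: 15 TMSE 2-hydroxy-2,6,8,10,12-pentamethyl-4-oxo-14-phenyltetradeca-7,9,11,13-tetraenoate (6R; C2 epimers)
Conditions: LDA (1.05 equiv), THF, –78 °C; then 14 (1.5 equiv), –78 °C; NH4Cl
Reagents that add atoms: none beyond 14
Why: Kinetic LDA deprotonation of the methyl ketone at CH3 followed by aldol addition to the pyruvate ketone. The new carbinol centre is destroyed in Step 9, so the epimer mixture is irrelevant.

**Step 9**
Reactants: 15
Product: 16 TMSE (2E,6R,7E,9E,11E,13E)-2,6,8,10,12-pentamethyl-4-oxo-14-phenyltetradeca-2,7,9,11,13-pentaenoate (the IMDA substrate)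
Conditions: Burgess reagent (1.5 equiv), PhMe, 50 °C; then DBU (0.3 equiv), rt
Reagents that add atoms: none
Why: Mild syn-dehydration of the tertiary β-hydroxy ketone, then DBU equilibration to the thermodynamic E-enedione. This has ketone and ester trans, as required for the exo-tether/ester-endo cycloaddition.

**Step 10**
Reactants: 16
Product: 17 trans-fused hydrindanone (TMSE ester; stereochemistry as in the SMILES, list below)
Conditions: Me2AlCl (1.2 equiv), CH2Cl2 (5 mM), –78 → –20 °C, dark
Reagents that add atoms: none
Why: Proposed new method: a Lewis-acid-promoted intramolecular Diels–Alder that forms both rings and four stereocentres in one step.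
- Mechanistic reasoning: The electron-rich terminal 2-methyl-1,3-diene (A4=A5–A6=A7) is tethered through a three-atom chain (A3, A2, A1) to an activated trisubstituted 4-oxo-enoate (A9=A8).
- Stereochemical consequences: The tether forces a fused mode with the ketone exo and the ester endo, giving a trans ring fusion. The all-E diene places A3 and the dienyl side chain on the same face. The E-dienophile puts the two Me groups (A7, A8) cis. The pseudo-equatorial A3-Me, anti to the diene, selects the diastereoface.
- Closest known reactions: type-1 IMDA of 1,3,8-nonatrien-7-ones to hydrindanones, and Lewis-acid Diels–Alder of 1,1-disubstituted dienes with α-substituted 4-oxo-enoates. What is new is closing a vicinal all-carbon quaternary pair in this pentaene enedione.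

**Step 11**
Reactants: 17; 18 N-phenylbis(trifluoromethanesulfonimide)
Product: 19 cyclopentenyl triflate (A1(OTf)=A2)
Conditions: KHMDS (1.2 equiv), THF, –78 °C; then 18 (1.3 equiv), –78 °C → 0 °C
Reagents that add atoms: 18, O=S(=O)(C(F)(F)F)N(c1ccccc1)S(=O)(=O)C(F)(F)F (supplies Tf)
Why: Kinetic deprotonation occurs at the unhindered A2 CH2, not at the neopentylic A9–H, so A9 is not epimerised. The ester has no α-H (A8 is quaternary).

**Step 12**
Reactants: 19; 20 diethylzinc
Product: 21 TMSE ester of the target
Conditions: Pd(PPh3)4 (5 mol%), 20 (2.5 equiv), THF, 45 °C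
Reagents that add atoms: 20, CC[Zn]CC (supplies Et)
Why: Negishi cross-coupling of an alkenyl triflate with a dialkylzinc creates the A1(Et)=A2 alkene. The ester and polyene tolerate it, and no stereocentre is altered.

**Step 13**
Reactants: 21
Product: 22 Zyggomphic acid B
Conditions: TBAF (3 equiv), THF, 0 °C → rt; then pH 4 work-up
Reagents that add atoms: none
Why: Fluoride-induced β-elimination of the 2-(trimethylsilyl)ethyl ester (loss of ethylene and Me3SiF) releases the hindered carboxylic acid under neutral conditions. This avoids hydrolysis of a carboxyl flanked by two quaternary carbons and leaves the polyene intact.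

**Compound list**
1 | (E)-pent-3-en-2-one | C/C=C/C(C)=O | starting material
2 | 2-methylprop-1-en-1-ylboronic acid | CC(C)=CB(O)O | starting material
3 | (R)-4,6-dimethylhept-5-en-2-one | CC(=O)C[C@@H](C)C=C(C)C | intermediate
4 | tert-butyl hydroperoxide | CC(C)(C)OO | reagent (starting material)
5 | (R,E)-7-hydroxy-4,6-dimethylhept-5-en-2-one | CC(=O)C[C@@H](C)/C=C(C)/CO | intermediate
6 | (R,E)-2,4-dimethyl-6-oxohept-2-enal | CC(=O)C[C@@H](C)/C=C(C)/C=O | intermediate
7 | 2-(triphenylphosphoranylidene)propanal | CC(C=O)=P(c1ccccc1)(c1ccccc1)c1ccccc1 | starting material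
8 | (2E,4E,6R)-2,4,6-trimethyl-8-oxonona-2,4-dienal | CC(=O)C[C@@H](C)/C=C(C)/C=C(C)/C=O | intermediate
9 | (2E,4E,6E,8R)-2,4,6,8-tetramethyl-10-oxoundeca-2,4,6-trienal | CC(=O)C[C@@H](C)/C=C(C)/C=C(C)/C=C(C)/C=O | intermediate
10 | 5-(benzylsulfonyl)-1-phenyl-1H-tetrazole | O=S(=O)(Cc1ccccc1)c1nnnn1-c1ccccc1 | starting material
11 | (4R,5E,7E,9E,11E)-4,6,8,10-tetramethyl-12-phenyldodeca-5,7,9,11-tetraen-2-one | CC(=O)C[C@@H](C)/C=C(C)/C=C(C)/C=C(C)/C=C/c1ccccc1 | intermediate
12 | pyruvic acid | CC(=O)C(=O)O | starting material
13 | 2-(trimethylsilyl)ethanol | C[Si](C)(C)CCO | starting material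
14 | 2-(trimethylsilyl)ethyl pyruvate | CC(=O)C(=O)OCC[Si](C)(C)C | intermediate
15 | aldol adduct (C2 epimers; 2-hydroxy-2-methyl-4-oxo tetraenoate TMSE ester) | C[Si](C)(C)CCOC(=O)C(C)(O)CC(=O)C[C@@H](C)/C=C(C)/C=C(C)/C=C(C)/C=C/c1ccccc1 | intermediate
16 | TMSE enedione IMDA substrate | C[Si](C)(C)CCOC(=O)/C(C)=C/C(=O)C[C@@H](C)/C=C(C)/C=C(C)/C=C(C)/C=C/c1ccccc1 | intermediate
17 | trans-fused hydrindanone (indene numbering: 1-oxo-3,4,6,7-tetramethyl-6-dienyl-7-carboxylate TMSE ester) | O=C1C[C@@H](C)[C@@H]2C(C)=C[C@](C)(/C=C(C)/C=C/c3ccccc3)[C@](C)(C(=O)OCC[Si](C)(C)C)[C@@H]12 | intermediate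
18 | N-phenylbis(trifluoromethanesulfonimide) | O=S(=O)(C(F)(F)F)N(c1ccccc1)S(=O)(=O)C(F)(F)F | reagent (starting material)
19 | cyclopentenyl triflate of 17 | FC(F)(F)S(=O)(=O)OC1=C[C@@H](C)[C@@H]2C(C)=C[C@](C)(/C=C(C)/C=C/c3ccccc3)[C@](C)(C(=O)OCC[Si](C)(C)C)[C@@H]12 | intermediate
20 | diethylzinc | CC[Zn]CC | reagent (starting material)
21 | TMSE ester of Zyggomphic acid B | CCC1=C[C@@H](C)[C@@H]2C(C)=C[C@](C)(/C=C(C)/C=C/c3ccccc3)[C@](C)(C(=O)OCC[Si](C)(C)C)[C@@H]12 | intermediate
22 | Zyggomphic acid B | CCC1=C[C@@H](C)[C@@H]2C(C)=C[C@](C)(/C=C(C)/C=C/c3ccccc3)[C@](C)(C(=O)O)[C@@H]12 | target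

**Total step count:** 13 (including the parallel preparation of 14).
**Longest linear sequence:** 12 steps (1 → 2 → 3 → 4 → 5 → 6 → 8 → 9 → 10 → 11 → 12 → 13).

**Three steps most likely to fail**
1. **Step 10, the IMDA (the proposed new step).** It may give the cis-fused or wrong-diastereoface adduct, or low conversion because of the vicinal quaternary centres and the sensitive polyene.
   - Fallback using known chemistry: build the A7–A8 pair by Ireland–Claisen rearrangement. Esterify a 2-(cyclopentenyl)propanoic acid bearing an A4 isopropenyl group with the tertiary allylic alcohol PhCH=CH–C(Me)(OH)–CH=C(Me)–CH=CH2, and rearrange through a chair transition state. Then close the cyclohexene by ring-closing metathesis between the new A7 vinyl and the isopropenyl.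
2. **Step 1, the BINOL-catalysed alkenylation.** A β-alkyl enone with a β,β-disubstituted alkenylboronate may give poor yield or ee.
   - Fallback using known chemistry: make (2E)-3,5-dimethylhexa-2,4-dienal by HWE of mesityl oxide and DIBAL/MnO2. Reduce it by organocatalytic enantioselective transfer hydrogenation (Hantzsch ester, chiral amine/acid) to (R)-3,5-dimethylhex-4-enal. Convert that to 3 by MeMgBr addition and oxidation.
3. **Step 6, the Julia–Kocienski olefination.** It may suffer enolisation of the ketone, or conjugate addition to the trienal.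
   - Fallback using known chemistry: convert the trienal 9 to the (E)-dienyl iodide by Takai–Utimoto olefination (CHI3/CrCl2), then install phenyl by Suzuki coupling with PhB(OH)2 and Pd to give 11.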